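**Assumption and shorthand (one line):** the three esters are angelates, (2Z)-2-methylbut-2-enoates (Ang); ring locants follow carvone: C1 (C=O), C2 (C–CH3), C3, C4, C5 (carries the side chain), C6; side chain C1′ (on C5, carries =CH2), C2′, C3′, C4′, C5′ (CMe2); α = ring face of the C5 side chain, β = the other face; TES = SiEt3.

## Retrosynthetic overview

1. Target 21 ⇐ 19 by C1–OH oxidation and 4-O-desilylation; 19 ⇐ bis-oxirane 18 by hydroxyl-directed, C3-selective trans-diaxial opening of the ring oxirane with angelic acid.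
2. 18 ⇐ triene-ol 16: the ring C2–C3 oxirane and the side-chain C4′–C5′ oxirane are closed in one operation by one chiral dioxirane.
3. 16 ⇐ enal 11: asymmetric allylation, cross-metathesis to the prenyl group, angeloylation, Luche reduction.
4. 11 ⇐ (R)-carvone 1: C4 oxygenation with singlet oxygen on the dienol ether, C6 oxygenation/angeloylation, isopropenyl CH3 → CHO.
5. Ring order: carbocycle from the chiral pool; then both oxiranes together; the ring oxirane is spent to place the C3 angelate, the side-chain oxirane stays.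

## Route

Step 1
Reactants: 1 (R)-(−)-carvone
Product: 2 through-conjugated TES dienol ether of carvone (C1=C2 and C3=C4)
Conditions: MeMgBr, FeCl3 (5 mol%), Et2O, −20 °C; then Et3SiCl, Et3N, HMPA, −20 °C → rt
Reagents that add atoms: chlorotriethylsilane CC[Si](Cl)(CC)CC
Why: The iron-ate base removes the γ-proton (C4–H) under thermodynamic control and the through-conjugated magnesium dienolate is O-silylated (thermodynamic silyl dienol ether formation); no stereocentre is made and C5 is untouched.

Step 2
Reactants: 2 TES dienol ether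
Product: 5 4β-(triethylsilyloxy)carvone, via silyloxy endoperoxide 3 (not isolated), via silylperoxy enone 4 (not isolated)
Conditions: O2, hν (visible), tetraphenylporphyrin (cat.), CH2Cl2, −78 °C; then PPh3, −78 °C → rt
Reagents that add atoms: dioxygen O=O
Why: Singlet oxygen adds [4+2] to the 1-silyloxy-1,3-diene on the face anti to the C5 isopropenyl group (sets C4–O β, trans to C5), the silyl peroxyketal collapses by O-to-O silyl shift to the γ-silylperoxy enone, and PPh3 deoxygenates the silyl peroxide to the silyl ether (photooxygenation / silyl migration / phosphine reduction).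

Step 3
Reactants: 5 4β-(triethylsilyloxy)carvone
Product: 8 6β-angeloyloxy-4β-(triethylsilyloxy)carvone, via potassium enolate 6 (not isolated), via potassium alkoxide 7 (not isolated)
Conditions: KN(SiMe3)2, THF, −78 °C; 3-phenyl-2-(phenylsulfonyl)oxaziridine, −78 °C; then filtered mixed anhydride from angelic acid, 2,4,6-Cl3C6H2COCl, Et3N (THF), −78 → 0 °C
Reagents that add atoms: 3-phenyl-2-(phenylsulfonyl)oxaziridine O=S(=O)(N1OC1c1ccccc1)c1ccccc1; angelic acid C/C=C(/C)C(=O)O
Why: Kinetic α′-deprotonation at C6 and Davis enolate hydroxylation anti to the adjacent C5 substituent set C6–O β (trans, equatorial, also the thermodynamic epimer), and the alkoxide is acylated in the same flask at the unhindered carbonyl of the Yamaguchi mixed anhydride, which transfers angelate without Z-to-E isomerisation.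

Step 4
Reactants: 8 6β-angeloyloxy-4β-(triethylsilyloxy)carvone
Product: 9 allylic chloride (C5 substituent 3-chloroprop-1-en-2-yl)
Conditions: Ca(OCl)2, CO2 (dry ice), CH2Cl2/H2O, 0 °C
Reagents that add atoms: calcium hypochlorite [Ca+2].[O-]Cl.[O-]Cl
Why: Ene-type allylic chlorination by HOCl takes only the electron-rich 1,1-disubstituted alkene and regenerates the exo-methylene with chlorine on the former methyl (as known for carvone itself); the enone and angelate alkenes are too electron-poor.

Step 5
Reactants: 9 allylic chloride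
Product: 11 enal (C5 substituent 3-oxoprop-1-en-2-yl), via alkoxymorpholinium chloride 10 (not isolated)
Conditions: N-methylmorpholine N-oxide (4 equiv), MeCN, rt → 40 °C
Reagents that add atoms: N-methylmorpholine N-oxide C[N+]1([O-])CCOCC1
Why: N-oxide oxidation of an activated halide (Ganem/Kornblum type): SN2 displacement of the allylic chloride by the N-oxide oxygen, then loss of N-methylmorpholine, gives the 2-substituted acrolein under near-neutral conditions that spare the α-acyloxy ketone.

Step 6
Reactants: 11 enal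
Product: 13 (2′S)-homoallylic alcohol (C5 substituent (3S)-3-hydroxyhexa-1,5-dien-2-yl), via borinate ester 12 (not isolated)
Conditions: dIpc2B(allyl) [B-allyldiisopinocampheylborane made from (+)-α-pinene], Et2O, −78 °C; then HOCH2CH2NH2, rt
Reagents that add atoms: B-allyldiisopinocampheylborane from (+)-α-pinene C=CCB([C@@H]1C[C@@H]2C[C@H]([C@H]1C)C2(C)C)[C@@H]1C[C@@H]2C[C@H]([C@H]1C)C2(C)C
Why: Brown asymmetric allylboration through a chair transition state adds allyl to the Si face of the aldehyde under reagent control (the remote C5 centre has no say) and gives the (S)-carbinol; the aldehyde reacts far faster than the enone ketone at −78 °C and the non-oxidative work-up protects the esters.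

Step 7
Reactants: 13 (2′S)-homoallylic alcohol
Product: 14 (2′S)-prenyl carbinol (C5 substituent (3S)-3-hydroxy-6-methylhepta-1,5-dien-2-yl)
Conditions: second-generation Grubbs catalyst RuCl2(=CHPh)(H2IMes)(PCy3) (5 mol%), 2-methylbut-2-ene (excess), CH2Cl2, 40 °C
Reagents that add atoms: 2-methylbut-2-ene CC=C(C)C
Why: Olefin cross-metathesis of the only monosubstituted alkene installs the prenyl terminus; the 1,1-disubstituted, enone and angelate alkenes are inert to the ruthenium carbene and no stereocentre is touched.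

Step 8
Reactants: 14 (2′S)-prenyl carbinol
Product: 15 bis-angelate enone (2′-O-angeloyl-14)
Conditions: angelic acid, 2,4,6-Cl3C6H2COCl, Et3N, toluene, rt; then 14, 75 °C (no DMAP)
Reagents that add atoms: angelic acid C/C=C(/C)C(=O)O
Why: Yamaguchi esterification of the secondary allylic alcohol through the mixed anhydride proceeds with retention at C2′ and, without DMAP, without angelate-to-tiglate isomerisation.

Step 9
Reactants: 15 bis-angelate enone
Product: 16 1α-allylic alcohol (1-OH cis to the C5 side chain)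
Conditions: NaBH4, CeCl3·7H2O, MeOH, −78 °C
Reagents that add atoms: none
Why: Luche 1,2-reduction with axial hydride delivery gives the equatorial 1α-alcohol (the carvone-to-cis-carveol sense), leaving the esters and alkenes untouched.

Step 10 (key step)
Reactants: 16 1α-allylic alcohol
Product: 18 bis-epoxide (2α,3α-epoxide; (4′S)-4′,5′-epoxide), via side-chain monoepoxide 17 (not isolated)
Conditions: 1,2:4,5-di-O-isopropylidene-β-L-erythro-2,3-hexodiulo-2,6-pyranose (40 mol%), Oxone (2KHSO5·KHSO4·K2SO4), K2CO3, Bu4NHSO4, MeCN/CH2(OMe)2/aq Na2B4O7–Na2(EDTA) buffer, pH ca. 10, −10 → 0 °C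
Reagents that add atoms: potassium peroxymonosulfate [K+].[O-]S(=O)(=O)OO
Why: Shi asymmetric epoxidation carried through both trisubstituted alkenes in one operation: the L-series dioxirane gives the (S)-oxirane at the prenyl group (spiro transition state, the sense known for 2-methylalk-2-enes) and, by the same model, attacks the α face of C2=C3, which is also the face anti to the 4β-silyloxy group; the 1,1-disubstituted alkene and the angelates are far less nucleophilic.

Step 11
Reactants: 18 bis-epoxide
Product: 19 3β,6β,2′-tris-O-angeloyl 1α,2α-diol (4β-OTES, side-chain oxirane intact)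
Conditions: Ti(OiPr)4 (1.5 equiv), angelic acid (3 equiv), CH2Cl2, rt
Reagents that add atoms: angelic acid C/C=C(/C)C(=O)O
Why: Sharpless-type Ti(OiPr)4-mediated opening of a 2,3-epoxy alcohol: the titanium alkoxide of the cis 1α-OH chelates and activates only the ring oxirane, and carboxylate attacks C3 with inversion (trans-diaxial, Fürst–Plattner) to give 3β-OAng and 2α-OH, while the non-chelating side-chain oxirane is not activated.

Step 12
Reactants: 19 tris-angelate diol
Product: 20 4-O-triethylsilyl target (C1 ketone)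
Conditions: Dess–Martin periodinane, NaHCO3, CH2Cl2, 0 °C → rt
Reagents that add atoms: none
Why: Dess–Martin oxidation of the only secondary alcohol restores the C1 ketone (the C2 alcohol is tertiary, the C4 alcohol is silylated) without touching any stereocentre.

Step 13
Reactants: 20 4-O-triethylsilyl target
Product: 21 target (CNP0145026.1)
Conditions: HF·pyridine, pyridine, THF, 0 °C
Reagents that add atoms: none
Why: Buffered HF·pyridine cleaves the secondary triethylsilyl ether under mildly acidic conditions that avoid base-induced 3-to-4 acyl migration and are tolerated by trisubstituted oxiranes (silyl ether deprotection).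

## Compound list

1 | (R)-(−)-carvone, (5R)-2-methyl-5-(prop-1-en-2-yl)cyclohex-2-en-1-one | C=C(C)[C@@H]1CC=C(C)C(=O)C1 | starting material
2 | triethyl{[(5S)-2-methyl-5-(prop-1-en-2-yl)cyclohexa-1,3-dien-1-yl]oxy}silane | C=C(C)[C@@H]1C=CC(C)=C(O[Si](CC)(CC)CC)C1 | intermediate
3 | silyloxy endoperoxide: β-face C1,C4-epidioxide of 2 (2,3-dioxabicyclo[2.2.2]oct-5-ene, OSiEt3 at the C1 bridgehead) | C=C(C)[C@@H]1[C@@H]2C=C(C)[C@@](O[Si](CC)(CC)CC)(OO2)C1 | intermediate
4 | 4β-(triethylsilylperoxy)carvone | C=C(C)[C@@H]1[C@@H](OO[Si](CC)(CC)CC)C=C(C)C(=O)C1 | intermediate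
5 | (4S,5R)-2-methyl-5-(prop-1-en-2-yl)-4-(triethylsilyloxy)cyclohex-2-en-1-one (4β-OTES, trans to the C5 group) | C=C(C)[C@@H]1[C@@H](O[Si](CC)(CC)CC)C=C(C)C(=O)C1 | intermediate
6 | potassium C1(O)=C6 enolate of 5 | C=C(C)[C@@H]1[C@@H](O[Si](CC)(CC)CC)C=C(C)C([O-])=C1.[K+] | intermediate
7 | potassium 6β-alkoxide (6β-oxido derivative of 5) | C=C(C)[C@@H]1[C@@H](O[Si](CC)(CC)CC)C=C(C)C(=O)[C@H]1[O-].[K+] | intermediate
8 | 6β-angeloyloxy-4β-(triethylsilyloxy)carvone (4,5-trans, 5,6-trans) | C=C(C)[C@@H]1[C@@H](O[Si](CC)(CC)CC)C=C(C)C(=O)[C@H]1OC(=O)/C(C)=C\C | intermediate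
9 | allylic chloride: 8 with 3-chloroprop-1-en-2-yl at C5 | C=C(CCl)[C@@H]1[C@@H](O[Si](CC)(CC)CC)C=C(C)C(=O)[C@H]1OC(=O)/C(C)=C\C | intermediate
10 | N-methyl-N-(allyloxy)morpholinium chloride derived from 9 | C=C(CO[N+]1(C)CCOCC1)[C@@H]1[C@@H](O[Si](CC)(CC)CC)C=C(C)C(=O)[C@H]1OC(=O)/C(C)=C\C.[Cl-] | intermediate
11 | enal: 8 with 3-oxoprop-1-en-2-yl at C5 | C=C(C=O)[C@@H]1[C@@H](O[Si](CC)(CC)CC)C=C(C)C(=O)[C@H]1OC(=O)/C(C)=C\C | intermediate
12 | diisopinocampheylborinate ester of 13 | C=C([C@@H]1[C@@H](O[Si](CC)(CC)CC)C=C(C)C(=O)[C@H]1OC(=O)/C(C)=C\C)[C@H](CC=C)OB([C@@H]1C[C@@H]2C[C@H]([C@H]1C)C2(C)C)[C@@H]1C[C@@H]2C[C@H]([C@H]1C)C2(C)C | intermediate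
13 | (2′S)-homoallylic alcohol: 8 with (3S)-3-hydroxyhexa-1,5-dien-2-yl at C5 | C=C([C@@H]1[C@@H](O[Si](CC)(CC)CC)C=C(C)C(=O)[C@H]1OC(=O)/C(C)=C\C)[C@H](CC=C)O | intermediate
14 | (2′S)-prenyl carbinol: 8 with (3S)-3-hydroxy-6-methylhepta-1,5-dien-2-yl at C5 | C=C([C@@H]1[C@@H](O[Si](CC)(CC)CC)C=C(C)C(=O)[C@H]1OC(=O)/C(C)=C\C)[C@H](CC=C(C)C)O | intermediate
15 | bis-angelate enone (2′-O-angeloyl-14) | C=C([C@@H]1[C@@H](O[Si](CC)(CC)CC)C=C(C)C(=O)[C@H]1OC(=O)/C(C)=C\C)[C@H](CC=C(C)C)OC(=O)/C(C)=C\C | intermediate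
16 | 1α-allylic alcohol of 15 (1-OH cis to the C5 side chain) | C=C([C@@H]1[C@@H](O[Si](CC)(CC)CC)C=C(C)[C@H](O)[C@H]1OC(=O)/C(C)=C\C)[C@H](CC=C(C)C)OC(=O)/C(C)=C\C | intermediate
17 | (4′S)-4′,5′-epoxide of 16 (ring alkene intact) | C=C([C@@H]1[C@@H](O[Si](CC)(CC)CC)C=C(C)[C@H](O)[C@H]1OC(=O)/C(C)=C\C)[C@H](C[C@@H]1OC1(C)C)OC(=O)/C(C)=C\C | intermediate
18 | bis-epoxide: 2α,3α-epoxy and (4′S)-4′,5′-epoxy derivative of 16 | C=C([C@@H]1[C@@H](O[Si](CC)(CC)CC)[C@@H]2O[C@]2(C)[C@H](O)[C@H]1OC(=O)/C(C)=C\C)[C@H](C[C@@H]1OC1(C)C)OC(=O)/C(C)=C\C | intermediate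
19 | 3β,6β,2′-tris-O-angeloyl 1α,2α-diol with 2β-CH3, 4β-OTES and (4′S)-oxirane | C=C([C@@H]1[C@@H](O[Si](CC)(CC)CC)[C@@H](OC(=O)/C(C)=C\C)[C@](C)(O)[C@H](O)[C@H]1OC(=O)/C(C)=C\C)[C@H](C[C@@H]1OC1(C)C)OC(=O)/C(C)=C\C | intermediate
20 | 4-O-triethylsilyl ether of the target | C=C([C@@H]1[C@@H](O[Si](CC)(CC)CC)[C@@H](OC(=O)/C(C)=C\C)[C@](C)(O)C(=O)[C@H]1OC(=O)/C(C)=C\C)[C@H](C[C@@H]1OC1(C)C)OC(=O)/C(C)=C\C | intermediate
21 | target: (2S,3R,4R,5R,6S)-3,6-bis(angeloyloxy)-2,4-dihydroxy-2-methyl-5-{(3S)-3-(angeloyloxy)-4-[(2S)-3,3-dimethyloxiran-2-yl]but-1-en-2-yl}cyclohexan-1-one | C=C([C@@H]1[C@@H](O)[C@@H](OC(=O)/C(C)=C\C)[C@](C)(O)C(=O)[C@H]1OC(=O)/C(C)=C\C)[C@H](C[C@@H]1OC1(C)C)OC(=O)/C(C)=C\C | target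

## Count and risk

Total steps: 13. Longest linear sequence: 13 (fully linear from 1).

**Most likely to fail, 1: step 10 (both oxiranes in one operation).** The ring alkene is a hindered allylic alcohol, slower than the prenyl group and not far above the 1,1-disubstituted alkene; its face selectivity rests on the catalyst model plus the 4β-silyloxy group; the basic medium may also move the 6-angelate to O1. Fallback: stop the dioxirane reaction after the fast side-chain epoxidation and isolate 17, then close the ring oxirane by hydroxyl-directed epoxidation with VO(acac)2 and t-BuOOH in CH2Cl2 at 0 °C, which delivers oxygen syn to the 1α-OH and touches only the allylic alcohol alkene. This sets out from 17 and comes back at 18; it makes no compound outside the list (F0).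

**Most likely to fail, 2: step 11 (titanium-mediated angelate opening of 18).** The Lewis acid may open or rearrange the side-chain oxirane (helped by the neighbouring C2′ angelate), move the 6-angelate to O1, or deliver isopropoxide instead of angelate. Fallback: open the ring oxirane before the side-chain oxirane exists. Setting out from 16, VO(acac)2/t-BuOOH gives the ring 2α,3α-monoepoxide F1; Ti(OiPr)4 and angelic acid, now free to be run warmer, give the tris-angelate 1α,2α-diol with intact prenyl group F2; Dess–Martin oxidation gives the C1 ketone F3; HF·pyridine gives the desilylated 4′,5′-alkene F4; a single last epoxidation of the prenyl group with the same L-series ketone and Oxone (2KHSO5·KHSO4·K2SO4) at pH 8 then comes back to the route at 21.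

**Most likely to fail, 3: step 2 (photooxygenation, silyl shift, deoxygenation).** Face selectivity at C4 may be only moderate, ene or α-attack may compete, and the silyl group may be lost instead of transferred. Fallback: setting out from 2, vinylogous Rubottom oxidation with dimethyldioxirane (acetone/CH2Cl2, −78 °C) epoxidises the C3=C4 bond anti to the C5 group and desilylative opening gives free trans-4-hydroxycarvone F5; silylation with Et3SiCl and imidazole in CH2Cl2 comes back to the route at 5, with the 4-epimer removed by chromatography at that stage.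

## Further compounds

F0 | step 10 | none | none
F1 | step 11 | ring 2α,3α-monoepoxide of 16 (prenyl group intact) | C=C([C@@H]1[C@@H](O[Si](CC)(CC)CC)[C@@H]2O[C@]2(C)[C@H](O)[C@H]1OC(=O)/C(C)=C\C)[C@H](CC=C(C)C)OC(=O)/C(C)=C\C
F2 | step 11 | 3β,6β,2′-tris-O-angeloyl 1α,2α-diol with 4β-OTES and intact prenyl group | C=C([C@@H]1[C@@H](O[Si](CC)(CC)CC)[C@@H](OC(=O)/C(C)=C\C)[C@](C)(O)[C@H](O)[C@H]1OC(=O)/C(C)=C\C)[C@H](CC=C(C)C)OC(=O)/C(C)=C\C
F3 | step 11 | C1 ketone of F2 (4-O-TES, 4′,5′-alkene) | C=C([C@@H]1[C@@H](O[Si](CC)(CC)CC)[C@@H](OC(=O)/C(C)=C\C)[C@](C)(O)C(=O)[C@H]1OC(=O)/C(C)=C\C)[C@H](CC=C(C)C)OC(=O)/C(C)=C\C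
F4 | step 11 | 4′,5′-deoxy target (desilylated F3, prenyl group in place of the oxirane) | C=C([C@@H]1[C@@H](O)[C@@H](OC(=O)/C(C)=C\C)[C@](C)(O)C(=O)[C@H]1OC(=O)/C(C)=C\C)[C@H](CC=C(C)C)OC(=O)/C(C)=C\C
F5 | step 2 | trans-4-hydroxycarvone, (4S,5R)-4-hydroxy-2-methyl-5-(prop-1-en-2-yl)cyclohex-2-en-1-one | C=C(C)[C@@H]1[C@@H](O)C=C(C)C(=O)C1
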